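Ring A is cut at the bond between the spiro carbon and the CMe2 carbon. The CMe2–CHBr pair is the footprint of a bromonium ion opened at its tertiary end. The spiro carbon, which lies between the methylidene-bearing carbon of ring A and the vinylic CH of ring B, is the central carbon of a latent 1,3-diketone. The precursor therefore holds the CMe2 carbon on oxygen, as a 5-bromo-6,6-dimethyloxane enol ether of a cyclohexenone. One Lewis-acid step moves this carbon from oxygen to carbon (a 1,3 shift through a bromonium/diketonate pair), closes the last ring and sets the spiro centre from the C–Br centre, which an enantioselective bromolactonisation installs.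

Key step: step 3

Remark: the target is read as (3Z,6S,8R)-8-bromo-3-(bromomethylidene)-7,7-dimethyl-11-methylidenespiro[5.5]undec-1-ene; ring A is the ring with CMe2, CHBr and the methylidene, ring B the ring with the bromomethylidene; compounds 1 and 3 are taken as purchasable.

Step 1
Reactants: 1 5-methylhex-4-enoic acid
Product: 2 (5R)-5-bromo-6,6-dimethyloxan-2-one
Conditions: N-bromosuccinimide, cinchona amino-thiocarbamate catalyst (10 mol%, quinine or quinidine series chosen to give R), CHCl3/toluene, −78 °C
Reagents that add atoms: N-bromosuccinimide O=C1CCC(=O)N1Br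
Why: Catalytic enantioselective bromolactonisation, in which the carboxylate held by the bifunctional catalyst opens the catalyst-bound bromonium ion at the tertiary carbon (6-endo, Markovnikov), so that the catalyst-controlled face of bromine delivery sets the C5 stereocentre as R.

Step 2
Reactants: 3 3-ethoxycyclohex-2-en-1-one; 2 (5R)-5-bromo-6,6-dimethyloxan-2-one
Product: 5 6-[(5R)-5-bromo-6,6-dimethyloxan-2-ylidene]-3-ethoxycyclohex-2-en-1-one, via lactol 4 (not isolated)
Conditions: LiN(iPr)2, THF, −78 °C; 2, −78 °C; AcOH, −78 °C; then pyridinium p-toluenesulfonate (cat.), 4 Å MS, CH2Cl2, rt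
Reagents that add atoms: none
Why: Crossed Claisen-type acylation of the kinetic α′ lithium enolate of the vinylogous ester by the δ-lactone should stop at the lithium lactolate at −78 °C, so that no free tertiary alkoxide can displace the bromide, and acid-catalysed dehydration towards the acidic ring α-hydrogen then gives the conjugated (push-pull) enol ether without touching the C–Br centre.

Step 3
Reactants: 5 6-[(5R)-5-bromo-6,6-dimethyloxan-2-ylidene]-3-ethoxycyclohex-2-en-1-one
Product: 6 (6R,10R)-10-bromo-3-ethoxy-11,11-dimethylspiro[5.5]undec-2-ene-1,7-dione
Conditions: Sc(OTf)3 (20 mol%), (CF3)2CHOH/CH2Cl2, 0 °C to rt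
Reagents that add atoms: none
Why: Sc(OTf)3 should bind the ketone oxygen and the oxane oxygen of the enol ether (the push-pull double bond isomerises freely to the chelating geometry), the tertiary C6–O bond then ionises with anchimeric help from the neighbouring bromine, and the central carbon of the resulting scandium 1,3-diketonate opens the bromonium ion at its tertiary carbon, anti to bromine. The closest known reaction types are the Lewis acid 1,3 oxygen-to-carbon rearrangement of cyclic enol ethers (Petasis–Ferrier type) and the bromonium-initiated cation–olefin cyclisation terminated by a 1,3-dicarbonyl unit. Ring A closes in a 6-(enolendo)-exo-tet mode through a chair transition state. The C–Br centre is not touched and keeps R; the new spiro centre is set by this centre together with the U-shaped chelate, which holds the tether syn to the CH2 arm of ring B, so that the carbonyl arm becomes equatorial and cis to the equatorial bromine (6R,10R). The step needs carbon rather than oxygen return of the ion pair, which is expected because oxygen return only regenerates 5 while C–C bond formation is irreversible, and the nucleophilic C2 of ring B cannot compete because it would have to close an eight-membered ring.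

Step 4
Reactants: 6 (6R,10R)-10-bromo-3-ethoxy-11,11-dimethylspiro[5.5]undec-2-ene-1,7-dione
Product: 7 (6S,8R)-8-bromo-3-ethoxy-7,7-dimethyl-11-methylidenespiro[5.5]undec-2-en-1-one
Conditions: Ph3PCH3Br, KN(SiMe3)2, THF, 0 °C; then 6, 0 °C to rt
Reagents that add atoms: methyltriphenylphosphonium bromide C[P+](c1ccccc1)(c1ccccc1)c1ccccc1.[Br-]
Why: Wittig methylenation should take place only at the saturated C7 ketone, since the C1 carbonyl is deactivated as a vinylogous ester, and an alkoxide-free ylide avoids retro-Claisen cleavage of the non-enolisable 1,3-diketone; no stereocentre is involved (the descriptor at C6 changes only through the priority rules).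

Step 5
Reactants: 7 (6S,8R)-8-bromo-3-ethoxy-7,7-dimethyl-11-methylidenespiro[5.5]undec-2-en-1-one
Product: 9 (6S,8R)-8-bromo-7,7-dimethyl-11-methylidenespiro[5.5]undec-1-en-3-one, via allylic alcohol 8 (not isolated)
Conditions: iBu2AlH, CH2Cl2, −78 °C; then 1 M HCl, THF, 0 °C
Reagents that add atoms: water O
Why: Stork–Danheiser transposition, in which 1,2-reduction of the vinylogous ester carbonyl followed by acid hydrolysis of the enol ether and loss of the allylic hydroxyl moves the carbonyl to C3 and leaves the ring B double bond at C1=C2 next to the untouched quaternary spiro centre, while iBu2AlH spares the alkyl bromide.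

Step 6
Reactants: 9 (6S,8R)-8-bromo-7,7-dimethyl-11-methylidenespiro[5.5]undec-1-en-3-one
Product: 10 (6S,8R)-8-bromo-3-(dibromomethylidene)-7,7-dimethyl-11-methylidenespiro[5.5]undec-1-ene
Conditions: CBr4, PPh3, Zn, CH2Cl2, rt; then 9, reflux
Reagents that add atoms: carbon tetrabromide BrC(Br)(Br)Br
Why: Ramirez dibromo-olefination (first stage of the Corey–Fuchs sequence) of the enone carbonyl with Ph3P=CBr2, pre-formed with zinc so that no Ph3PBr2 or HBr reaches the 1,1-disubstituted alkene, gives a geminal dibromide and therefore raises no question of alkene geometry.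

Step 7
Reactants: 10 (6S,8R)-8-bromo-3-(dibromomethylidene)-7,7-dimethyl-11-methylidenespiro[5.5]undec-1-ene
Product: 11 (3Z,6S,8R)-8-bromo-3-(bromomethylidene)-7,7-dimethyl-11-methylidenespiro[5.5]undec-1-ene
Conditions: Pd(PPh3)4 (5 mol%), Bu3SnH (1.05 equiv), toluene, rt
Reagents that add atoms: none
Why: Palladium-catalysed tin hydride hydrogenolysis of a 1,1-dibromoalkene, in which zerovalent palladium should insert into the less shielded C–Br bond on the C4 side (anti to the C1=C2 double bond, the outer position of the s-trans diene, as in 1,1-dibromo-1,3-dienes) and hydride delivery with retention leaves the bromine syn to C2, which is the Z geometry, while the secondary alkyl bromide does not react with the palladium catalyst at room temperature.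

Compound list
1 | 5-methylhex-4-enoic acid | CC(C)=CCCC(=O)O | starting material
2 | (5R)-5-bromo-6,6-dimethyloxan-2-one | O=C1CC[C@@H](Br)C(C)(C)O1 | intermediate
3 | 3-ethoxycyclohex-2-en-1-one | CCOC1=CC(=O)CCC1 | starting material
4 | 6-[(5R)-5-bromo-2-hydroxy-6,6-dimethyloxan-2-yl]-3-ethoxycyclohex-2-en-1-one (lactol, epimers at the hemiketal carbon and at C6 of the enone ring, not isolated) | CCOC1=CC(=O)C(CC1)C2(O)CC[C@@H](Br)C(C)(C)O2 | intermediate
5 | 6-[(5R)-5-bromo-6,6-dimethyloxan-2-ylidene]-3-ethoxycyclohex-2-en-1-one (geometry of the exocyclic double bond not controlled and erased in step 3) | CCOC1=CC(=O)C(CC1)=C2CC[C@@H](Br)C(C)(C)O2 | intermediate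
6 | (6R,10R)-10-bromo-3-ethoxy-11,11-dimethylspiro[5.5]undec-2-ene-1,7-dione | O=C1CC[C@@H](Br)C(C)(C)[C@@]12C(=O)C=C(OCC)CC2 | intermediate
7 | (6S,8R)-8-bromo-3-ethoxy-7,7-dimethyl-11-methylidenespiro[5.5]undec-2-en-1-one | C=C1CC[C@@H](Br)C(C)(C)[C@@]12C(=O)C=C(OCC)CC2 | intermediate
8 | (6S,8R)-8-bromo-3-ethoxy-7,7-dimethyl-11-methylidenespiro[5.5]undec-2-en-1-ol (C1 epimers, not isolated) | C=C1CC[C@@H](Br)C(C)(C)[C@@]12C(O)C=C(OCC)CC2 | intermediate
9 | (6S,8R)-8-bromo-7,7-dimethyl-11-methylidenespiro[5.5]undec-1-en-3-one | C=C1CC[C@@H](Br)C(C)(C)[C@@]12C=CC(=O)CC2 | intermediate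
10 | (6S,8R)-8-bromo-3-(dibromomethylidene)-7,7-dimethyl-11-methylidenespiro[5.5]undec-1-ene | C=C1CC[C@@H](Br)C(C)(C)[C@@]12C=CC(=C(Br)Br)CC2 | intermediate
11 | (3Z,6S,8R)-8-bromo-3-(bromomethylidene)-7,7-dimethyl-11-methylidenespiro[5.5]undec-1-ene | C=C1CC[C@@H](Br)C(C)(C)[C@@]12C=C/C(=C\Br)CC2 | target

Total step count: 7
Longest linear sequence: 7 steps (1 to 11; 3 enters in step 2)

Steps most likely to fail

1. Step 3 (key step). Ion-pair return to oxygen or proton loss from the cationic carbon may outrun bond formation between two fully substituted carbons, and reaction through a non-chelated diketonate would erode facial selectivity at the spiro carbon. The fallback sets out from lactol 4, isolated from step 2 without the dehydration; 4 is in equilibrium with its open-chain tautomer 6-[(4R)-4-bromo-5-hydroxy-5-methylhexanoyl]-3-ethoxycyclohex-2-en-1-one F1. Treatment with SnCl4 (2 equiv) in CH2Cl2 at −78 to −20 °C should first form the trichlorotin diketonate chelate, which ties up both oxygens, and then ionise the tertiary alcohol. This is a cation–olefin cyclisation terminated by a metal-chelated 1,3-dicarbonyl unit, in which return to oxygen is not possible. It comes back to the route at 6.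

2. Step 2. The enolate may act as a base towards the bromolactone (α-deprotonation followed by loss of bromide), or the lactolate may collapse to an alkoxide that closes onto the C–Br carbon. The fallback sets out from 1 and 3 and reverses the order of acylation and bromination. Acid 1 is activated with carbonyldiimidazole to 1-(5-methylhex-4-enoyl)imidazole F2, which acylates the lithium enolate of 3 to give 3-ethoxy-6-(5-methylhex-4-enoyl)cyclohex-2-en-1-one F3. A catalytic enantioselective bromocyclisation of this olefinic 1,3-dicarbonyl compound (N-bromosuccinimide, the same amino-thiocarbamate catalyst class, −78 °C), with the enol oxygen opening the bromonium ion at the tertiary carbon, should give 5 directly. It comes back to the route at 5 and bypasses 2 and 4.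

3. Step 7. Discrimination between the two geminal C–Br bonds in the oxidative addition may be insufficient, or over-reduction may occur, so that a mixture of geometries results. The fallback sets out from 9. A Wittig reaction with bromomethylidenetriphenylphosphorane (from (bromomethyl)triphenylphosphonium bromide and NaN(SiMe3)2, THF, −78 °C) should give 11 together with its 3E isomer, (3E,6S,8R)-8-bromo-3-(bromomethylidene)-7,7-dimethyl-11-methylidenespiro[5.5]undec-1-ene F4. The two are separated on AgNO3-impregnated silica, and F4 is re-equilibrated by irradiation with catalytic diphenyl disulfide and recycled. It comes back to the route at 11 and bypasses 10.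

Further compounds
F1 | step 3 | 6-[(4R)-4-bromo-5-hydroxy-5-methylhexanoyl]-3-ethoxycyclohex-2-en-1-one | CCOC1=CC(=O)C(CC1)C(=O)CC[C@@H](Br)C(C)(C)O
F2 | step 2 | 1-(5-methylhex-4-enoyl)imidazole | CC(C)=CCCC(=O)n1ccnc1
F3 | step 2 | 3-ethoxy-6-(5-methylhex-4-enoyl)cyclohex-2-en-1-one | CCOC1=CC(=O)C(CC1)C(=O)CCC=C(C)C
F4 | step 7 | (3E,6S,8R)-8-bromo-3-(bromomethylidene)-7,7-dimethyl-11-methylidenespiro[5.5]undec-1-ene | C=C1CC[C@@H](Br)C(C)(C)[C@@]12C=C/C(=C/Br)CC2
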